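The data are simulated for substances that don't exist; the scatter is artificial.

The easy step can be read straight off Thursday's run. Electrophile meets nucleophile and target appears, and dividing target gained by electrophile lost takes time out of the two rates, giving a share s = 67.1% at 80.0 s, a reading that carries the scatter of the run. If each target formed sets one acid free, s is the acid to be taken up per electrophile used. The cover Q, the free base charged divided by s times the electrophile charged, then says whether the free base can hold that acid.

| flask | electrophile | nucleophile | free base | remark | time |
|---|---|---|---|---|---|
| Thursday's | 0.32 M | 0.32 M | 0.77 M | run made earlier |  |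
| flask | 0.32 M | 0.320 M | 0.384 M |  | 12 min |

Thursday's run (percent of the electrophile charged)

| time / s | electrophile / % | target / % |
|---|---|---|
| 10.0 | 92.9 | 8.0 |
| 12.0 | 87.4 | 7.9 |
| 20.0 | 85.5 | 13.6 |
| 30.0 | 77.6 | 16.6 |
| 40.0 | 73.1 | 19.6 |
| 60.0 | 65.6 | 22.7 |
| 80.0 | 58.3 | 28.0 |

(readings scatter by 1 percentage point)

- part of the electrophile that has reacted at 12 min
- share of the unused nucleophile that is free and not bound as protonated nucleophile, at 12 min

- the numbers in the tables scatter with a standard deviation of 1 percentage point
- the earlier runs do not show how much of nucleophile is bound; that part of a forecast is a guess
- no earlier run changes the charge of free base; that part of a forecast is a guess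

Thursday's flask and this flask differ in one charge, the free base, and their covers are 3.58 and 1.79. Because both stand above one, the free base should not be the limiting reagent in either, so the electrophile in this flask should keep falling as on Thursday, for longer. On Thursday the reciprocal of the electrophile fraction left, less one, grows roughly in proportion to time, and carried to 12 min that gives 86.6% reacted. With the whole electrophile charge reacted, this flask would keep 44.0% of its free base to compete for acid, but the runs do not show how strongly the nucleophile binds it.

The forecast, lower on the electrophile than this reckoning, gives 82% (70% to 91%) reacted and 70% (35% to 95%) free, noting that “Thursday's clean kinetics only suggest the base outcompetes the nucleophile modestly”.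

This flask gives 92.3% of the electrophile reacted and 86.8% of the unused nucleophile free, with these steps running:

    nucleophile + acid set free ⇌ protonated nucleophile, settled at all times (K = 370 L mol⁻¹)
    electrophile + nucleophile → acid set free + target (k = 0.0290 L mol⁻¹ s⁻¹)
    nucleophile + target → over-reaction product (k = 0.0130 L mol⁻¹ s⁻¹)
    electrophile + target → side product (k = 0.0150 L mol⁻¹ s⁻¹)
    acid set free + free base ⇌ salt of the base (K = 8100 L mol⁻¹, k = 1.10 L mol⁻¹ s⁻¹)

At Thursday's last reading time, changing the free base charge to this flask's moves the reacted part from 40.7% to 39.8%, while the longer time alone lifts it to 93.1%. With 92.3% of the electrophile reacted, Q reckons 48.4% of the free base left in this flask, which holds 46% of it at 12.0 min. The neighbour charged with 0.15 M of free base has a cover of 0.698, below one, and at 12.0 min it holds 6.9% of its free base, with 33.9% of its unused nucleophile free.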